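The route rests on disconnecting the quinone ring (C1–C6) at C4–C5. C1–C4, carrying the C3 side chain and the C2 oxygen masked as a tert-butyl ether, come from a squarate; C5(OMe) and C6(H) come from a (Z)-2-methoxyvinyl anion. Heating the resulting 4-hydroxy-4-(methoxyvinyl)cyclobutenone releases ring strain by 4π opening to a dienylketene, whose 6π closure makes the C4–C5 bond and the six-membered ring in one operation, with the oxygens at C1, C2, C4 and C5 already placed and differentiated. The precursor carries the (R)-carbinol, taken from (R)-epichlorohydrin, as a silyl ether so that no hydroxyl can intercept the ketene.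

Key step: step 7

Assumption: di-tert-butyl squarate is taken as a catalogue compound.

Step 1
Reactants: 1 (R)-epichlorohydrin; 2 decylmagnesium bromide
Product: 3 (R)-1-chlorotridecan-2-ol
Conditions: CuI (10 mol%), THF, −40 °C to −20 °C; aq. NH4Cl
Reagents that add atoms: none
Why: Copper-catalysed Grignard opening of the epoxide (SN2 at the unsubstituted ring carbon) leaves the C–O stereocentre untouched, so the (R) configuration of 1 passes into 3 (CH2Cl still outranks the alkyl arm), and in the cold the chloroalkoxide should not close to an epoxide.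

Step 2
Reactants: 3 (R)-1-chlorotridecan-2-ol; 4 di-tert-butyl squarate (3,4-di-tert-butoxycyclobut-3-ene-1,2-dione)
Product: 6 2,3-di-tert-butoxy-4-hydroxy-4-[(R)-2-hydroxytridecyl]cyclobut-2-en-1-one (both C4 epimers), via β-oxido alkyllithium 5 (not isolated)
Conditions: n-BuLi (1.0 equiv), THF, −78 °C; lithium naphthalenide (2.0 equiv), −78 °C; cannulate into 4 (1.3 equiv), THF, −78 °C; aq. NH4Cl
Reagents that add atoms: none
Why: O-deprotonation followed by reductive lithiation of the C–Cl bond (arene radical-anion method) should give dianion 5, which resists β-elimination at −78 °C because oxide is a very poor leaving group, and its organolithium 1,2-addition to one carbonyl of the symmetric squarate ester gives the carbinol; the side-chain stereocentre is untouched and the new ring carbinol centre is erased in step 4.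

Step 3
Reactants: 6 2,3-di-tert-butoxy-4-hydroxy-4-[(R)-2-hydroxytridecyl]cyclobut-2-en-1-one
Product: 7 2,3-di-tert-butoxy-4-hydroxy-4-[(R)-2-(tert-butyldimethylsilyloxy)tridecyl]cyclobut-2-en-1-one
Conditions: TBSCl, imidazole, DMF, 0 °C to rt
Reagents that add atoms: tert-butyldimethylsilyl chloride (TBSCl), CC(C)(C)[Si](C)(C)Cl
Why: Silyl ether formation with TBSCl and imidazole is selective for the secondary hydroxyl, the tertiary ring carbinol being too hindered, and it masks the one hydroxyl that could later capture a ketene.

Step 4
Reactants: 7 2,3-di-tert-butoxy-4-hydroxy-4-[(R)-2-(tert-butyldimethylsilyloxy)tridecyl]cyclobut-2-en-1-one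
Product: 8 3-tert-butoxy-4-[(R)-2-(tert-butyldimethylsilyloxy)tridecyl]cyclobut-3-ene-1,2-dione
Conditions: TFAA, Et2O, −78 °C to 0 °C; aq. NaHCO3
Reagents that add atoms: none
Why: Trifluoroacetylation of the tertiary carbinol, ionisation to an alkoxy-stabilised cyclobutenyl cation and loss of isobutene from the resulting oxocarbenium ion (the squarate-adduct-to-cyclobutenedione rearrangement) should give the 3-alkoxy-4-alkylcyclobutenedione under conditions too cold and brief to harm the silyl ether or the remaining tert-butyl vinylogous ester.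

Step 5
Reactants: 9 bromoacetaldehyde dimethyl acetal
Product: 10 (Z)-1-bromo-2-methoxyethene
Conditions: TMSOTf, i-Pr2NEt, CH2Cl2, −20 °C to rt; fractional distillation
Reagents that add atoms: none
Why: Silyl triflate ionisation of the acetal to an oxocarbenium ion and amine deprotonation (acetal-to-enol-ether elimination) should give the bromo enol ether, the Z isomer being favoured by the cis preference of 1-halo-2-alkoxyethenes and freed from E isomer by distillation.

Step 6
Reactants: 10 (Z)-1-bromo-2-methoxyethene; 8 3-tert-butoxy-4-[(R)-2-(tert-butyldimethylsilyloxy)tridecyl]cyclobut-3-ene-1,2-dione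
Product: 12 3-tert-butoxy-4-hydroxy-4-[(Z)-2-methoxyvinyl]-2-[(R)-2-(tert-butyldimethylsilyloxy)tridecyl]cyclobut-2-en-1-one (both C4 epimers), via (Z)-2-methoxyvinyllithium 11 (not isolated)
Conditions: 10 (1.3 equiv), t-BuLi (2.5 equiv), THF, −78 °C; add 8, −78 °C; aq. NH4Cl at −78 °C
Reagents that add atoms: none
Why: Bromine–lithium exchange proceeds with retention of alkene geometry to the O-chelated vinyllithium 11, which cannot undergo anti β-elimination at −78 °C, and organolithium 1,2-addition then occurs at the more electrophilic ketone carbonyl next to the tert-butoxy-bearing carbon and not at the vinylogous-ester carbonyl; the new carbinol centre forms as both epimers, which does not matter because it becomes aromatic.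

Step 7
Reactants: 12 3-tert-butoxy-4-hydroxy-4-[(Z)-2-methoxyvinyl]-2-[(R)-2-(tert-butyldimethylsilyloxy)tridecyl]cyclobut-2-en-1-one
Product: 15 2-tert-butoxy-5-methoxy-3-[(R)-2-(tert-butyldimethylsilyloxy)tridecyl]benzene-1,4-diol, via dienylketene 13 (not isolated), via cyclohexadienone 14 (not isolated)
Conditions: toluene (degassed, 0.02 M), 110 °C, argon; crude 15 taken on directly
Reagents that add atoms: none
Why: Thermal conrotatory 4π electrocyclic opening of the strained cyclobutenone gives dienylketene 13, and 6π electrocyclisation between the ketene carbon and the methoxy-bearing vinyl carbon forms the C4–C5 bond (quinone numbering) of cyclohexadienone 14, which enolises to the aromatic hydroquinone 15. The closest known reaction type is the thermal ring expansion of squarate-derived 4-alkenyl- and 4-aryl-4-hydroxycyclobutenones to hydroquinones. The one ring formed, the six-membered carbocycle, is closed by disrotatory 6π electrocyclisation of a ketene-terminated triene, which should tolerate the inward methoxy group because the ketene terminus is sterically undemanding. No stereocentre is created: the ring carbinol carbon and the transient CH(OMe) carbon both end as aromatic carbons, so the epimers of 12 converge, and the side-chain (R)-carbinol is a spectator. The step needs outward rotation of the hydroxyl, which the donor oxygen on the breaking bond secures by torquoselectivity and which places the methoxyvinyl group cis to the ketene; the silyl ether keeps any hydroxyl from adding to the ketene, and the placement of the side chain between the tert-butoxy carbon and the carbonyl next to C–OMe is inherited from step 6.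

Step 8
Reactants: 15 2-tert-butoxy-5-methoxy-3-[(R)-2-(tert-butyldimethylsilyloxy)tridecyl]benzene-1,4-diol
Product: 16 2-tert-butoxy-5-methoxy-3-[(R)-2-(tert-butyldimethylsilyloxy)tridecyl]-1,4-benzoquinone
Conditions: Ag2O, Na2SO4, Et2O, rt
Reagents that add atoms: none
Why: Dehydrogenation of the electron-rich hydroquinone to the para-quinone with Ag2O is neutral and mild, so the silyl ether, the tert-butyl ether and the stereocentre are untouched.

Step 9
Reactants: 16 2-tert-butoxy-5-methoxy-3-[(R)-2-(tert-butyldimethylsilyloxy)tridecyl]-1,4-benzoquinone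
Product: 17 2-tert-butoxy-3-[(R)-2-hydroxytridecyl]-5-methoxy-1,4-benzoquinone
Conditions: HF·pyridine, pyridine, THF, 0 °C to rt; crude 17 acetylated at once
Reagents that add atoms: none
Why: Fluoride-mediated desilylation in pyridine-buffered HF·pyridine is weakly acidic and non-basic, so the tert-butyl and methyl vinylogous esters should persist and the neutral alcohol should be too poor a nucleophile to add to the quinone.

Step 10
Reactants: 17 2-tert-butoxy-3-[(R)-2-hydroxytridecyl]-5-methoxy-1,4-benzoquinone
Product: 18 2-tert-butoxy-3-[(R)-2-acetoxytridecyl]-5-methoxy-1,4-benzoquinone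
Conditions: Ac2O, pyridine, DMAP (cat.), CH2Cl2, 0 °C
Reagents that add atoms: acetic anhydride, CC(=O)OC(C)=O
Why: DMAP-catalysed acylation of the secondary alcohol (nucleophilic catalysis) touches only the O–H bond, so the configuration at the carbinol carbon is retained.

Step 11
Reactants: 18 2-tert-butoxy-3-[(R)-2-acetoxytridecyl]-5-methoxy-1,4-benzoquinone
Product: 19 2-hydroxy-3-[(R)-2-acetoxytridecyl]-5-methoxy-1,4-benzoquinone (target)
Conditions: TFA, CH2Cl2, 0 °C to rt
Reagents that add atoms: none
Why: Acidolysis of the tert-butyl vinylogous ester (E1 loss of isobutene, as for a tert-butyl ester) unmasks the C2 hydroxyl, while the acetate and the methyl ether are stable to anhydrous TFA.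

Compound list
1 | (R)-epichlorohydrin | ClC[C@H]1CO1 | starting material
2 | decylmagnesium bromide | CCCCCCCCCC[Mg]Br | starting material
3 | (R)-1-chlorotridecan-2-ol | CCCCCCCCCCC[C@H](CCl)O | intermediate
4 | di-tert-butyl squarate (3,4-di-tert-butoxycyclobut-3-ene-1,2-dione) | CC(C)(C)OC1=C(OC(C)(C)C)C(=O)C1=O | starting material
5 | 1-lithio-2-(lithiooxy)tridecane, the C,O-dilithio derivative of 3 with the same spatial arrangement at C2 (CIP label S because CH2Li ranks below the alkyl arm) | CCCCCCCCCCC[C@H](C[Li])O[Li] | intermediate (not isolated)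
6 | 2,3-di-tert-butoxy-4-hydroxy-4-[(R)-2-hydroxytridecyl]cyclobut-2-en-1-one, both C4 epimers | CCCCCCCCCCC[C@H](CC1(O)C(OC(C)(C)C)=C(OC(C)(C)C)C1=O)O | intermediate
7 | 2,3-di-tert-butoxy-4-hydroxy-4-[(R)-2-(tert-butyldimethylsilyloxy)tridecyl]cyclobut-2-en-1-one, both C4 epimers | CCCCCCCCCCC[C@H](CC1(O)C(OC(C)(C)C)=C(OC(C)(C)C)C1=O)O[Si](C)(C)C(C)(C)C | intermediate
8 | 3-tert-butoxy-4-[(R)-2-(tert-butyldimethylsilyloxy)tridecyl]cyclobut-3-ene-1,2-dione | CCCCCCCCCCC[C@H](CC1=C(OC(C)(C)C)C(=O)C1=O)O[Si](C)(C)C(C)(C)C | intermediate
9 | bromoacetaldehyde dimethyl acetal | COC(CBr)OC | starting material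
10 | (Z)-1-bromo-2-methoxyethene | CO/C=C\Br | intermediate
11 | (Z)-2-methoxyvinyllithium | CO/C=C\[Li] | intermediate (not isolated)
12 | 3-tert-butoxy-4-hydroxy-4-[(Z)-2-methoxyvinyl]-2-[(R)-2-(tert-butyldimethylsilyloxy)tridecyl]cyclobut-2-en-1-one, both C4 epimers | CCCCCCCCCCC[C@H](CC1=C(OC(C)(C)C)C(O)(/C=C\OC)C1=O)O[Si](C)(C)C(C)(C)C | intermediate
13 | (3Z,5Z)-3-tert-butoxy-4-hydroxy-6-methoxy-2-[(R)-2-(tert-butyldimethylsilyloxy)tridecyl]hexa-1,3,5-trien-1-one (dienylketene) | CCCCCCCCCCC[C@H](CC(=C=O)/C(OC(C)(C)C)=C(O)\C=C/OC)O[Si](C)(C)C(C)(C)C | intermediate (not isolated)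
14 | 3-tert-butoxy-4-hydroxy-6-methoxy-2-[(R)-2-(tert-butyldimethylsilyloxy)tridecyl]cyclohexa-2,4-dien-1-one, both C6 epimers | CCCCCCCCCCC[C@H](CC1=C(OC(C)(C)C)C(O)=CC(OC)C1=O)O[Si](C)(C)C(C)(C)C | intermediate (not isolated)
15 | 2-tert-butoxy-5-methoxy-3-[(R)-2-(tert-butyldimethylsilyloxy)tridecyl]benzene-1,4-diol | CCCCCCCCCCC[C@H](Cc1c(O)c(OC)cc(O)c1OC(C)(C)C)O[Si](C)(C)C(C)(C)C | intermediate
16 | 2-tert-butoxy-5-methoxy-3-[(R)-2-(tert-butyldimethylsilyloxy)tridecyl]-1,4-benzoquinone | CCCCCCCCCCC[C@H](CC1=C(OC(C)(C)C)C(=O)C=C(OC)C1=O)O[Si](C)(C)C(C)(C)C | intermediate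
17 | 2-tert-butoxy-3-[(R)-2-hydroxytridecyl]-5-methoxy-1,4-benzoquinone | CCCCCCCCCCC[C@H](CC1=C(OC(C)(C)C)C(=O)C=C(OC)C1=O)O | intermediate
18 | 2-tert-butoxy-3-[(R)-2-acetoxytridecyl]-5-methoxy-1,4-benzoquinone | CCCCCCCCCCC[C@H](CC1=C(OC(C)(C)C)C(=O)C=C(OC)C1=O)OC(C)=O | intermediate
19 | 2-hydroxy-3-[(R)-2-acetoxytridecyl]-5-methoxy-1,4-benzoquinone | CCCCCCCCCCC[C@H](CC1=C(O)C(=O)C=C(OC)C1=O)OC(C)=O | target

Total step count: 11. Longest linear sequence: 10 steps (steps 1–4 and 6–11, from 1); step 5 is a one-step side branch.

Steps most likely to fail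

Step 2. The reductive lithiation may be incomplete, or the dianion may lose lithium oxide to give 1-tridecene before it is transferred. Any arene radical anion that survives would reduce the squarate by electron transfer instead of letting the carbanion add. Fallback: set out from 3 and exchange chloride for iodide (NaI, acetone, reflux, Finkelstein reaction) to give (R)-1-iodotridecan-2-ol F1. Deprotonation with MeLi and iodine–lithium exchange with t-BuLi (2 equiv) in Et2O at −78 °C should give the same dianion 5 without any electron-transfer reagent. Its addition to 4 as in step 2 comes back to the route at 6.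

Step 7. If the inward methoxy group slows the 6π closure, the dienylketene can revert to the cyclobutenone and drain through the minor hydroxyl-inward opening into lactonisation to a butenolide. Prolonged heating also risks thermal loss of isobutene from the tert-butyl ether. Fallback: the alkynyl version of the ring expansion, setting out from 8 (with 10 as the two-carbon source). Treating 10 with LiN(i-Pr)2 (2 equiv, THF, −78 °C to 0 °C) should give lithium methoxyacetylide F2 by dehydrobromination and deprotonation. Its addition to 8 at −78 °C, with the same carbonyl selectivity, gives 3-tert-butoxy-4-hydroxy-4-(methoxyethynyl)-2-[(R)-2-(tert-butyldimethylsilyloxy)tridecyl]cyclobut-2-en-1-one F3. Heating F3 in toluene should open the ring and close it through a diradical that takes the hydroxyl hydrogen, which delivers the quinone directly; the route is rejoined at 16.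

Step 9. The freed secondary hydroxyl could add to the neighbouring tert-butoxy-bearing quinone carbon and expel tert-butanol (dihydrofuran ring closure), or the tert-butyl group could be lost early in the acidic fluoride medium. Fallback: reverse the order of unmasking, setting out from 16. TFA in CH2Cl2 at 0 °C first gives 2-hydroxy-5-methoxy-3-[(R)-2-(tert-butyldimethylsilyloxy)tridecyl]-1,4-benzoquinone F4, in which C2 is a vinylogous acid carbon and no longer an acceptor carrying a leaving group; partial desilylation here is harmless because it leads on to the next compound. HF·pyridine then gives 2-hydroxy-3-[(R)-2-hydroxytridecyl]-5-methoxy-1,4-benzoquinone F5. Ac2O and pyridine give 2-acetoxy-3-[(R)-2-acetoxytridecyl]-5-methoxy-1,4-benzoquinone F6. Selective hydrolysis of the quinonyl acetate, a vinylogous mixed anhydride, with aq. NaHCO3 in THF leaves the alkyl acetate and comes back to the route at 19.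

Further compounds
F1 | step 2 | (R)-1-iodotridecan-2-ol | CCCCCCCCCCC[C@H](CI)O
F2 | step 7 | lithium methoxyacetylide | COC#C[Li]
F3 | step 7 | 3-tert-butoxy-4-hydroxy-4-(methoxyethynyl)-2-[(R)-2-(tert-butyldimethylsilyloxy)tridecyl]cyclobut-2-en-1-one | CCCCCCCCCCC[C@H](CC1=C(OC(C)(C)C)C(O)(C#COC)C1=O)O[Si](C)(C)C(C)(C)C
F4 | step 9 | 2-hydroxy-5-methoxy-3-[(R)-2-(tert-butyldimethylsilyloxy)tridecyl]-1,4-benzoquinone | CCCCCCCCCCC[C@H](CC1=C(O)C(=O)C=C(OC)C1=O)O[Si](C)(C)C(C)(C)C
F5 | step 9 | 2-hydroxy-3-[(R)-2-hydroxytridecyl]-5-methoxy-1,4-benzoquinone | CCCCCCCCCCC[C@H](CC1=C(O)C(=O)C=C(OC)C1=O)O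
F6 | step 9 | 2-acetoxy-3-[(R)-2-acetoxytridecyl]-5-methoxy-1,4-benzoquinone | CCCCCCCCCCC[C@H](CC1=C(OC(C)=O)C(=O)C=C(OC)C1=O)OC(C)=O
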